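| flask | substrate | partner | protic impurity | time |
|---|---|---|---|---|
| north-east | 0.80 M (fed, over 0.40 s) | 1.00 equiv | 0.0160 M | 2.0 min |
| north | 0.80 M (fed, over 0.80 s) | 1.00 equiv | 0.0160 M | 2.0 min |
| west | 0.80 M (fed, over 1.5 s) | 1.00 equiv | 0.0160 M | 2.0 min |
| east | 0.80 M (fed, over 3.0 s) | 1.00 equiv | 0.0160 M | 2.0 min |
| south-west | 0.80 M (fed, over 6.0 s) | 1.00 equiv | 0.0160 M | 2.0 min |

    substrate + partner → intermediate A (k1 = 0.025 L mol⁻¹ s⁻¹)
    substrate + partner → intermediate B (k2 = 0.061 L mol⁻¹ s⁻¹)
    substrate ⇌ intermediate C (K3 = 2.1, k3 = 0.087 s⁻¹)
    intermediate C → intermediate D (k4 = 0.0026 s⁻¹)
    partner + intermediate C ⇌ intermediate E (K5 = 2.1 L mol⁻¹, k5 = 0.015 L mol⁻¹ s⁻¹)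
    partner + intermediate D → product (k6 = 0.10 L mol⁻¹ s⁻¹)
    intermediate A ⇌ intermediate B (K7 = 1.2, k7 = 0.0033 s⁻¹)
    partner + protic impurity → quenched reagent (k8 = 2.3 L mol⁻¹ s⁻¹)

- amount of product at the end, in percent of the substrate charged for north-east, north, west, east, south-west, in this order
- how the row runs (falls all the way / hardly changes / rises all the way / falls, then rises / rises, then falls)

- "hardly changes" means that all values lie within two and a half points (for a concentration: within two and a half percent of the largest)
- run time (north-east): 2.0 min

- Slowness of the feed is what I suspect first in this run. Substrate dosed at a steady rate arrives, on average, half the dosing time late. Between north-east and south-west that delay differs by 2.33% of the run time, and I carry this share, the feed lateness, from flask to flask.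
- If product climbs steadily near the end, a later feed costs about that share of the product itself. Even a full yield would then lose 2.33% of the charge, which is inside the margin asked, so I commit to a row that hardly changes.
- The feed is short on the flask's own clock too. Substrate goes to intermediate C with a half-life of 7.97 s by the forward step alone, longer than the 6.0 s of the longest feed.
- The protic impurity is the second setting to watch. Partner reacts with it 26.7 times faster, per unit of concentration, than with substrate by the two direct routes together.
- With partner at its charge, the impurity's half-life is 0.377 s. I put the answer back in and go round once more: partner short by the whole impurity charge gives 0.384 s. The quench takes 2.00% of the partner charge, and I expect that same toll in each flask.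
- My reckoning gives the spread of the row, not its level. The forecast gives 6.3%, 6.3%, 6.3%, 6.3% and 6.2%, a row that hardly changes, on the ground that “the dosing time barely matters”.
- The flask gives 5.32%, 5.32%, 5.30%, 5.27% and 5.22%, and the row hardly changes.
- In north-east, half the turnover of substrate and partner into intermediate A up to 2.00 min is done after 10.6 s, longer than the south-west feed of 6.0 s. The feed lateness of 2.33% stands against a relative drop in product of 1.88% from north-east to south-west, and between north-east and east the feed lateness of 1.08% stands against a relative drop of 0.940%.

The constants used here belong to no real substance; what happens was integrated by code.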